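**Retrosynthetic overview**
- Feature: the ring C carbonyl carbon C4 sits on C4a of ring A. Both carbons ortho to C4a carry oxygen (C8a–O1 and C5–O5). Ring A plus C4 is therefore a mirror-symmetric 2,6-dihydroxybenzaldehyde, and either hydroxyl can direct a metal to the formyl C–H and later become O1.
- Key disconnection: C4–C3 and O1–C2 of ring C. This gives an A-ring aldehyde that already carries O7 as a neopentyl sulfate diester, and a B-ring aroyl sulfoxonium ylide that supplies C3 and C2.
- Endgame: the 3'-sulfate comes from a temporary cyclic sulfate across O3'/O4', opened at sulfur with loss of the better 4'-phenoxide. The 7-sulfate is unmasked by azide dealkylation.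
- Ring order: rings A and B are bought. Pyranone ring C is formed in step 5. The temporary 1,3,2-dioxathiole ring on ring B is formed in step 7 and opened in step 8.

Key step: step 5

Remark: the target has no stereocentre and no stereogenic axis, so there is no enantiomer to select. The sulfate monoesters are carried as sodium salts, and the bis(hydrogen sulfate) drawn in the SMILES is released only in the last step.

**Step 1**
Reactants: 1 neopentyl alcohol
Product: 2 neopentyl chlorosulfate
Conditions: SO2Cl2 (1.05 equiv), pyridine (1.0 equiv), Et2O, −78 °C → rt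
Reagents that add atoms: sulfuryl chloride O=S(=O)(Cl)Cl
Why: O-sulfonylation of an alcohol by sulfuryl chloride, in which the neopentyl skeleton blocks chloride displacement at carbon, so the chlorosulfate should survive isolation.

**Step 2**
Reactants: 3 2,4,6-trihydroxybenzaldehyde; 2 neopentyl chlorosulfate
Product: 4 4-formyl-3,5-dihydroxyphenyl neopentyl sulfate
Conditions: 3 (1.2 equiv), NaH (1.2 equiv), THF–DMPU, 0 °C; 2 (1.0 equiv) added slowly, 0 °C → rt
Reagents that add atoms: none
Why: Sulfuryl transfer from an alkyl chlorosulfate to a phenoxide, where the formyl oxygen can hold only one ortho hydroxyl in a hydrogen bond at a time, so selectivity rests on O4 being the most acidic (para to CHO) and least hindered site, supported by one equivalent of base and a limiting, bulky electrophile.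

**Step 3**
Reactants: 5 3,4-bis(benzyloxy)benzoic acid
Product: 6 3,4-bis(benzyloxy)benzoyl chloride
Conditions: (COCl)2 (1.3 equiv), DMF (cat.), CH2Cl2, 0 °C → rt; evaporate
Reagents that add atoms: oxalyl chloride O=C(Cl)C(=O)Cl
Why: Acid chloride formation through the Vilsmeier-type chloroiminium catalyst, under conditions that leave benzyl aryl ethers intact.

**Step 4**
Reactants: 7 trimethylsulfoxonium iodide; 6 3,4-bis(benzyloxy)benzoyl chloride
Product: 9 1-[3,4-bis(benzyloxy)phenyl]-2-[dimethyl(oxo)-λ6-sulfanylidene]ethan-1-one, via dimethylsulfoxonium methylide 8 (not isolated)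
Conditions: 7 (3 equiv), KOtBu (3 equiv), THF, reflux; cool to 0 °C, add 6 (1 equiv), 0 °C → rt
Reagents that add atoms: none
Why: C-acylation of the Corey–Chaykovsky sulfoxonium methylide by an acid chloride, in which a second equivalent of methylide deprotonates the acylated salt to give the stabilised keto ylide.

**Step 5**
Reactants: 4 4-formyl-3,5-dihydroxyphenyl neopentyl sulfate; 9 1-[3,4-bis(benzyloxy)phenyl]-2-[dimethyl(oxo)-λ6-sulfanylidene]ethan-1-one
Product: 11 3',4'-di-O-benzylluteolin 7-(neopentyl sulfate), via 1,3-diketone 10 (not isolated)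
Conditions: [Cp*RhCl2]2 (4 mol %), AgSbF6 (16 mol %), CsOPiv (0.3 equiv), PivOH (1 equiv), 9 (1.3 equiv), DCE, 80 °C, N2
Reagents that add atoms: none
Why: Pivalate-assisted exchange binds one phenoxide of 4 to Cp*Rh(III), and the formyl C–H is then cleaved by concerted metalation–deprotonation to a five-membered acyl rhodacycle (Rh–O–C(aryl)–C(aryl)–C=O), so the future C4 becomes a metal-bound acyl nucleophile. The carbanionic carbon of 9 binds to rhodium, DMSO leaves to give a rhodium carbene, migratory insertion of the carbene into the Rh–acyl bond forms C4–C3, and protonolysis by PivOH releases diketone 10 and returns the catalyst without an external oxidant. An ortho hydroxyl of 10 then adds to the aroyl carbonyl (6-exo-trig hemiketal formation, O1–C2), and acid-promoted loss of water closes the aromatic pyranone ring C. The closest known reaction type is the rhodium(III)-catalysed annulation of salicylaldehydes with aroyl sulfoxonium ylides to 2-arylchromones, applied here to a 2,6-dihydroxy substrate. The step needs formyl C–H cleavage in preference to arene C–H cleavage, CO loss or O-phenacylation of the phenols: the O-bound metal can reach only the formyl hydrogen through a five-membered ring, both aryl C–H bonds of 4 are meta to the formyl group and flanked by two oxygens, and the PivOH/pivalate buffer should keep the ylide largely unprotonated. No stereocentre is formed and no regiochemical question arises, because the mirror plane of 4 makes both hydroxyls equivalent and the unused one ends as the chelated 5-OH.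

**Step 6**
Reactants: 11 3',4'-di-O-benzylluteolin 7-(neopentyl sulfate)
Product: 12 luteolin 7-(neopentyl sulfate)
Conditions: H2 (1 atm), 10% Pd/C, THF–MeOH, rt
Reagents that add atoms: none
Why: Catalytic hydrogenolysis of benzyl aryl ethers, under mild conditions at which the flavone C2=C3 bond and the S(VI) sulfate diester should not be reduced.

**Step 7**
Reactants: 12 luteolin 7-(neopentyl sulfate)
Product: 13 luteolin 3',4'-cyclic sulfate 7-(neopentyl sulfate)
Conditions: 1,1'-sulfonyldiimidazole (1.1 equiv), KF (4 equiv), THF (dilute), 50 °C; filtration through silica, no aqueous work-up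
Reagents that add atoms: 1,1'-sulfonyldiimidazole O=S(=O)(n1ccnc1)n1ccnc1
Why: Known cyclic-sulfate synthesis from a catechol by sulfuryl transfer, in which the more acidic 4'-OH should form the aryl imidazole-1-sulfonate and the neighbouring O3' displaces the second imidazole in a five-membered closure at sulfur, while the 5-OH hydrogen-bonded to C4=O and the neopentyl diester stay untouched.

**Step 8**
Reactants: 13 luteolin 3',4'-cyclic sulfate 7-(neopentyl sulfate)
Product: 14 sodium luteolin 7-(neopentyl sulfate) 3'-sulfate
Conditions: 0.05 M aq NaOH (2.1 equiv), THF, 0 °C, minutes; AcOH to pH 6–7; C18 (H2O–MeOH)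
Reagents that add atoms: sodium hydroxide [Na+].[OH-]
Why: Alkaline hydrolysis of a catechol cyclic sulfate, where hydroxide attacks the strained ring sulfur many orders of magnitude faster than the acyclic 7-sulfate diester, and the S–O bond to O4' should break because that phenoxide is conjugated through C1'–C2=C3–C4=O and is the better leaving group, leaving the sulfate on O3'.

**Step 9**
Reactants: 14 sodium luteolin 7-(neopentyl sulfate) 3'-sulfate
Product: 15 disodium luteolin 7,3'-disulfate
Conditions: NaN3 (4 equiv), DMF, 65 °C; precipitate with Et2O (washings not concentrated); C18 (H2O–MeOH)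
Reagents that add atoms: sodium azide [Na+].[N-]=[N+]=[N-]
Why: SN2 dealkylation of a neopentyl sulfate diester by azide, feasible at the hindered carbon because the aryl sulfate monoester anion is an excellent leaving group, while aryl sulfate salts and free phenols are inert in neutral DMF.

**Step 10**
Reactants: 15 disodium luteolin 7,3'-disulfate
Product: 16 luteolin 7,3'-disulfate
Conditions: Dowex 50W-X8 (H+ form), H2O, 0–5 °C; freeze-dry at once
Reagents that add atoms: none
Why: Cation exchange on a sulfonic acid resin replaces Na+ by H+, with cold and brief contact because aryl hydrogen sulfates hydrolyse under their own acidity.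

**Compound list**
1 | neopentyl alcohol (2,2-dimethylpropan-1-ol) | CC(C)(C)CO | starting material
2 | neopentyl chlorosulfate | CC(C)(C)COS(=O)(=O)Cl | intermediate
3 | 2,4,6-trihydroxybenzaldehyde | O=Cc1c(O)cc(O)cc1O | starting material
4 | 4-formyl-3,5-dihydroxyphenyl neopentyl sulfate | O=Cc1c(O)cc(OS(=O)(=O)OCC(C)(C)C)cc1O | intermediate
5 | 3,4-bis(benzyloxy)benzoic acid | O=C(O)c1ccc(OCc2ccccc2)c(OCc2ccccc2)c1 | starting material
6 | 3,4-bis(benzyloxy)benzoyl chloride | O=C(Cl)c1ccc(OCc2ccccc2)c(OCc2ccccc2)c1 | intermediate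
7 | trimethylsulfoxonium iodide | C[S+](C)(C)=O.[I-] | starting material
8 | dimethylsulfoxonium methylide (not isolated) | CS(C)(=O)=C | intermediate
9 | 1-[3,4-bis(benzyloxy)phenyl]-2-[dimethyl(oxo)-λ6-sulfanylidene]ethan-1-one | CS(C)(=O)=CC(=O)c1ccc(OCc2ccccc2)c(OCc2ccccc2)c1 | intermediate
10 | 4-{3-[3,4-bis(benzyloxy)phenyl]-3-oxopropanoyl}-3,5-dihydroxyphenyl neopentyl sulfate (not isolated) | O=C(CC(=O)c1ccc(OCc2ccccc2)c(OCc2ccccc2)c1)c1c(O)cc(OS(=O)(=O)OCC(C)(C)C)cc1O | intermediate
11 | 3',4'-di-O-benzylluteolin 7-(neopentyl sulfate) | O=c1cc(-c2ccc(OCc3ccccc3)c(OCc3ccccc3)c2)oc2cc(OS(=O)(=O)OCC(C)(C)C)cc(O)c12 | intermediate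
12 | luteolin 7-(neopentyl sulfate) | O=c1cc(-c2ccc(O)c(O)c2)oc2cc(OS(=O)(=O)OCC(C)(C)C)cc(O)c12 | intermediate
13 | luteolin 3',4'-cyclic sulfate 7-(neopentyl sulfate) | O=c1cc(-c2ccc3c(c2)OS(=O)(=O)O3)oc2cc(OS(=O)(=O)OCC(C)(C)C)cc(O)c12 | intermediate
14 | sodium luteolin 7-(neopentyl sulfate) 3'-sulfate | O=c1cc(-c2ccc(O)c(OS(=O)(=O)[O-])c2)oc2cc(OS(=O)(=O)OCC(C)(C)C)cc(O)c12.[Na+] | intermediate
15 | disodium luteolin 7,3'-disulfate | O=c1cc(-c2ccc(O)c(OS(=O)(=O)[O-])c2)oc2cc(OS(=O)(=O)[O-])cc(O)c12.[Na+].[Na+] | intermediate
16 | luteolin 7,3'-disulfate | O=c1cc(-c2ccc(O)c(OS(=O)(=O)O)c2)oc2cc(OS(=O)(=O)O)cc(O)c12 | target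

**Step count**
- Total step count: 10.
- Longest linear sequence: 8 steps (1 → 2 → 5 → 6 → 7 → 8 → 9 → 10). The B-ring branch 3 → 4 → 5 → … → 10 is equally long.

**Steps most likely to fail**

1. **Step 5.**
   - What may go wrong: the acyl–rhodium intermediate may lose CO. The acidic phenols may protonate the ylide and be O-alkylated with loss of DMSO. The two phenoxides may tie up the catalyst.
   - Fallback (sets out from 4, comes back at 11): both hydroxyls of 4 are capped with MOMCl and iPr2NEt in CH2Cl2 to give 4-formyl-3,5-bis(methoxymethoxy)phenyl neopentyl sulfate F1.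
   - The lithium enolate of purchased 3',4'-bis(benzyloxy)acetophenone (CC(=O)c1ccc(OCc2ccccc2)c(OCc2ccccc2)c1; LDA, THF, −78 °C) is added to the aldehyde to give the racemic aldol adduct 4-{3-[3,4-bis(benzyloxy)phenyl]-1-hydroxy-3-oxopropyl}-3,5-bis(methoxymethoxy)phenyl neopentyl sulfate F2.
   - Dess–Martin periodinane oxidises F2, removing its only stereocentre, to the protected diketone 4-{3-[3,4-bis(benzyloxy)phenyl]-3-oxopropanoyl}-3,5-bis(methoxymethoxy)phenyl neopentyl sulfate F3.
   - HCl in MeOH–THF at 50 °C removes both MOM groups and cyclodehydrates through 10 to 11.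

2. **Step 8.**
   - What may go wrong: discrimination between the two aryl O–S bonds may be poor during ring opening, giving regioisomeric ionic monosulfates that are hard to separate. The sensitive cyclic sulfate may also be lost between steps 7 and 8.
   - Fallback (sets out from 12, comes back at 15, and bypasses steps 7–9): the para-conjugated 4'-OH of 12 is benzylated selectively (BnBr 1.0 equiv, NaHCO3, NaI, DMF, 40 °C), as is done for 3,4-dihydroxybenzaldehyde. This gives neutral, chromatographable 4'-O-benzylluteolin 7-(neopentyl sulfate) F4.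
   - The 3'-OH of F4 is sulfated with 2 (NaH 1.0 equiv, THF–DMPU, with the 5-OH chelated) to give 4'-O-benzylluteolin 7,3'-bis(neopentyl sulfate) F5.
   - NaN3 in DMF at 65 °C removes both neopentyl groups to give disodium 4'-O-benzylluteolin 7,3'-disulfate F6.
   - Hydrogenolysis (H2, Pd/C, MeOH–H2O) then gives 15.

3. **Step 2.**
   - What may go wrong: site selectivity among three phenols may be poor, because one ortho hydroxyl is always unchelated. Over-sulfation may follow proton exchange between the product and the starting anion.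
   - Fallback (sets out from 2, comes back at 4): purchased 2,4,6-trihydroxybenzoic acid is condensed with acetone (TFAA, TFA) to give 5,7-dihydroxy-2,2-dimethyl-4H-1,3-benzodioxin-4-one F7. One ortho oxygen of F7 is tied into the acetonide and the other is chelated to the lactone carbonyl.
   - Only O7 of F7 then reacts with 2 (NaH 1.0 equiv, THF–DMPU), giving 5-hydroxy-2,2-dimethyl-4-oxo-4H-1,3-benzodioxin-7-yl neopentyl sulfate F8.
   - DIBAL-H (3 equiv, CH2Cl2, −78 °C, Rochelle salt work-up) reduces the benzodioxinone of F8 to the salicylaldehyde level and releases 4.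

**Further compounds**
F1 | step 5 | 4-formyl-3,5-bis(methoxymethoxy)phenyl neopentyl sulfate | O=Cc1c(OCOC)cc(OS(=O)(=O)OCC(C)(C)C)cc1OCOC
F2 | step 5 | (±)-4-{3-[3,4-bis(benzyloxy)phenyl]-1-hydroxy-3-oxopropyl}-3,5-bis(methoxymethoxy)phenyl neopentyl sulfate | OC(CC(=O)c1ccc(OCc2ccccc2)c(OCc2ccccc2)c1)c1c(OCOC)cc(OS(=O)(=O)OCC(C)(C)C)cc1OCOC
F3 | step 5 | 4-{3-[3,4-bis(benzyloxy)phenyl]-3-oxopropanoyl}-3,5-bis(methoxymethoxy)phenyl neopentyl sulfate | O=C(CC(=O)c1ccc(OCc2ccccc2)c(OCc2ccccc2)c1)c1c(OCOC)cc(OS(=O)(=O)OCC(C)(C)C)cc1OCOC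
F4 | step 8 | 4'-O-benzylluteolin 7-(neopentyl sulfate) | O=c1cc(-c2ccc(OCc3ccccc3)c(O)c2)oc2cc(OS(=O)(=O)OCC(C)(C)C)cc(O)c12
F5 | step 8 | 4'-O-benzylluteolin 7,3'-bis(neopentyl sulfate) | O=c1cc(-c2ccc(OCc3ccccc3)c(OS(=O)(=O)OCC(C)(C)C)c2)oc2cc(OS(=O)(=O)OCC(C)(C)C)cc(O)c12
F6 | step 8 | disodium 4'-O-benzylluteolin 7,3'-disulfate | O=c1cc(-c2ccc(OCc3ccccc3)c(OS(=O)(=O)[O-])c2)oc2cc(OS(=O)(=O)[O-])cc(O)c12.[Na+].[Na+]
F7 | step 2 | 5,7-dihydroxy-2,2-dimethyl-4H-1,3-benzodioxin-4-one | CC1(C)OC(=O)c2c(O)cc(O)cc2O1
F8 | step 2 | 5-hydroxy-2,2-dimethyl-4-oxo-4H-1,3-benzodioxin-7-yl neopentyl sulfate | CC1(C)OC(=O)c2c(O)cc(OS(=O)(=O)OCC(C)(C)C)cc2O1
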